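**Retrosynthetic overview**
1. Longipinane numbering is used: C1 ketone, C2=C3(Me), bridgeheads C4 and C11, C5 cyclobutane CH, C6 CMe2, C7 O-epoxy ester, C8 CH2, C9 O-angelate, C10 C(Me). The O7 epoxy ester is attached in the last step. The O9 angelate goes on before the ring-forming work.
2. The cyclobutane C4–C5–C11–C10 is cut at C5–C11 (C11 ketone enolate displacing a C5 mesylate). The cyclohexenone is cut at C3–C4 (epoxide-derived C4 radical adding to a C1 ynone). The seven-membered ring is cut at C4=C5 (ring-closing metathesis).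
3. The remaining chain, vinyl–C6(Me)(CH2CO2R)–C7H(O)–C8H2–C9H(O)–C10(Me)(CH2CO2R)–vinyl, is cut at C6–C7 and C9–C10 at once. This gives propane-1,3-diol and two molecules of one allenoate.
4. Enabling feature: the segment C6–C7–C8–C9–C10 of the seven-membered ring has a hidden C2 axis through C8. It is an anti (7R,9R) 1,3-diol flanked by two methyl-bearing quaternary carbons, each bonded to one cyclobutane carbon (C5, C4). The surplus acetate arm on C6 is later cut down to the second methyl group.
5. Ring order: two temporary γ-lactones, then the seven-membered, six-membered and four-membered rings.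

Key step: step 2

Assumption: the (R)-ligand is taken to deliver the 7R,9R series by analogy with related iridium-catalysed allylations. If the sense is opposite, the (S)-ligand is used.

**Step 1**
Reactants: 1 but-2-yn-1-ol; 2 triethyl orthoacetate
Product: 3 ethyl 3-methylpenta-3,4-dienoate
Conditions: EtCO2H (5 mol %), neat, 140 °C, EtOH distilled off
Reagents that add atoms: none
Why: Johnson orthoester Claisen rearrangement of a propargylic alcohol should give the β-allenic ester by [3,3] shift onto the methyl-bearing alkyne carbon; no stereocenter is formed.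

**Step 2**
Reactants: 4 propane-1,3-diol; 3 ethyl 3-methylpenta-3,4-dienoate (3 equiv)
Product: 6 (4S,5R,4'S,5'R)-5,5'-methylenebis(4-ethenyl-4-methyloxolan-2-one), via diol diester 5 (not isolated)
Conditions: [Ir(cod)Cl]2 (5 mol %), (R)-SEGPHOS (10 mol %), 4-chloro-3-nitrobenzoic acid (20 mol %), allyl acetate (10 mol %), Cs2CO3 (20 mol %), THF, 70 °C; then PPTS (10 mol %), 60 °C
Reagents that add atoms: none
Why: The cyclometallated trivalent iridium alkoxide of one CH2OH terminus undergoes β-hydride elimination, the iridium hydride hydrometallates the terminal C=C of 3 to a primary σ-allyl, and this adds through its γ-carbon to the transient aldehyde in a closed chair; the sequence then repeats at the other terminus, so C9–C10 and C6–C7 form in one redox-neutral operation and free malondialdehyde never exists. The closest known reaction types are the two-directional iridium-catalysed transfer-hydrogenative allylation of propane-1,3-diol and the reverse prenylation and tert-(hydroxy)prenylation of primary alcohols with allenes or vinyl epoxides. No ring closes in the C–C bond formations; the two γ-lactones close afterwards by 5-exo-trig acyl substitution of each new carbinol on its own ester arm, which protects O7 and O9 without extra steps. C7 and C9 are set by the chiral ligand, and C6 and C10 by the E geometry of the σ-allyl (the larger CH2CO2Et group lies trans to CH2–Ir to avoid allylic strain), so each hydroxyl ends up anti to the ester arm. The step needs branched regioselectivity, secured by the chair SE2' addition, and inertness of the products, secured by the hindered neopentyl carbinols that resist dehydrogenation. Doing the event twice under the same catalyst should shift stereo-errors into a separable diastereomer and raise the enantiopurity of the C2-symmetric product.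

**Step 3**
Reactants: 6 bis-lactone diene
Product: 7 C2-symmetric tricyclic bis-lactone (6S,7R,9R,10S; cis-cycloheptene C4=C5 flanked by two cis-fused butyrolactones on opposite faces)
Conditions: second-generation Hoveyda–Grubbs catalyst (5 mol %), toluene (2 mM), 80 °C, argon sparge
Reagents that add atoms: none
Why: Ring-closing metathesis of the two vinyl groups, which cannot isomerise for lack of allylic hydrogen, should close the seven-membered ring and keep the C2 axis; no stereocenter is formed.

**Step 4**
Reactants: 7 tricyclic bis-lactone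
Product: 8 lithium carboxylate (one lactone opened; free 7R-OH; CH2CO2Li on 6S-C6)
Conditions: LiOH·H2O (1.0 equiv), THF/H2O, 0 °C; freeze-dried, used crude
Reagents that add atoms: lithium hydroxide [Li+].[OH-]
Why: Saponification opens one of two homotopic lactones, so mono-opening gives one compound whichever ring reacts (desymmetrisation of a C2-symmetric compound); unreacted 7 is recycled.

**Step 5**
Reactants: 8 lithium carboxylate
Product: 10 carboxylic acid (7R-OTBS; CH2CO2H on C6; 9R,10S lactone kept), via bis-silyl compound 9 (not isolated)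
Conditions: TBSOTf (2.5 equiv), 2,6-lutidine, CH2Cl2, 0 °C; then K2CO3 (cat.), MeOH/H2O; citric acid to pH 4
Reagents that add atoms: tert-butyldimethylsilyl triflate CC(C)(C)[Si](C)(C)OS(=O)(=O)C(F)(F)F
Why: Silyl triflate silylation caps O7 and the carboxylate, and mild solvolysis cleaves only the labile silyl ester, so relactonisation is blocked.

**Step 6**
Reactants: 10 carboxylic acid
Product: 12 lactone (6,6-dimethyl; 7R-OTBS; 9R,10S; C4=C5), via Barton ester 11 (not isolated)
Conditions: 1-hydroxypyridine-2(1H)-thione, DCC, CH2Cl2, dark, 0 °C; then PhSH (10 equiv), white LED, 0 °C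
Reagents that add atoms: 1-hydroxypyridine-2(1H)-thione ON1C=CC=CC1=S (atoms only in 11)
Why: Barton reductive decarboxylation turns the acetate arm into the second C6 methyl group and erases the C6 stereocenter; excess thiophenol should trap the primary radical faster than its 1,2-vinyl shift.

**Step 7**
Reactants: 12 lactone; 13 1-propynylmagnesium bromide
Product: 14 ynone alcohol (C1 ynone on the C11 methylene; free 9R-OH; 10S)
Conditions: 13 (1.2 equiv), THF, −78 to −30 °C; aq NH4Cl
Reagents that add atoms: none
Why: Addition of an alkynyl Grignard reagent to a lactone should stop after one addition because the tetrahedral magnesium alkoxide collapses only on work-up; C2, C3 and the C3 methyl group are brought in.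

**Step 8**
Reactants: 14 ynone alcohol; 15 angelic acid
Product: 17 9-O-angelate ynone, via mixed anhydride 16 (not isolated)
Conditions: 15, 2,4,6-trichlorobenzoyl chloride, Et3N, toluene, rt; then 14, 80 °C
Reagents that add atoms: 2,4,6-trichlorobenzoyl chloride O=C(Cl)c1c(Cl)cc(Cl)cc1Cl (atoms only in 16)
Why: Yamaguchi-type mixed-anhydride acylation run without a nucleophilic catalyst should acylate the hindered C9 alcohol while keeping the Z geometry of the angeloyl group.

**Step 9**
Reactants: 17 angelate ynone
Product: 18 4S,5R-epoxide (oxygen syn to the C10 methyl group, anti to the C10 side chain)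
Conditions: mCPBA, NaHCO3, CH2Cl2, 0 °C
Reagents that add atoms: 3-chloroperbenzoic acid OOC(=O)c1cccc(Cl)c1
Why: Prilezhaev epoxidation should take the only electron-rich alkene (ynone and conjugated ester are deactivated) on the face that carries the small allylic methyl group of C10.

**Step 10**
Reactants: 18 epoxide
Product: 19 bicyclic hydroxy enone (cis-fused six- and seven-membered rings; 4R, 5S-OH, 7R, 9R, 10S)
Conditions: Cp2TiCl2 (20 mol %), Mn, 2,4,6-collidine·HCl, THF, rt
Reagents that add atoms: none
Why: Nugent–RajanBabu reductive epoxide opening by trivalent titanium gives the C4 radical, which adds 6-endo-dig to the β-carbon C3 of the ynone from the face of its tether (cis ring fusion, C4 set), while C5–O keeps its configuration and the vinyl radical is reduced and protonated to the enone.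

**Step 11**
Reactants: 19 hydroxy enone
Product: 20 C5 mesylate
Conditions: MsCl, Et3N, CH2Cl2, −10 °C
Reagents that add atoms: methanesulfonyl chloride CS(=O)(=O)Cl
Why: Sulfonylation of the only free hydroxyl proceeds with retention at C5 and installs the leaving group trans to C3.

**Step 12**
Reactants: 20 mesylate
Product: 21 tricyclic 7-O-TBS 9-O-angelate (4R,5S,7R,9R,10R,11R)
Conditions: LiHMDS (1.1 equiv), THF, −78 °C; DMPU, −78 to 40 °C
Reagents that add atoms: none
Why: Intramolecular enolate alkylation (4-exo-tet keto-sulfonate cyclisation, the established route to bicyclo[3.1.1]heptanones): the kinetic cross-conjugated C11 enolate attacks C5 opposite to the mesylate, which inverts C5, and C11 is fixed by the bridge.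

**Step 13**
Reactants: 21 silyl ether
Product: 22 7-hydroxy 9-O-angelate
Conditions: HF·pyridine, pyridine/THF, 0 °C to rt
Reagents that add atoms: none
Why: Fluoride-mediated desilylation frees O7 and should leave enone, cyclobutane and angelate untouched.

**Step 14**
Reactants: 23 (E)-2-methylbut-2-en-1-ol
Product: 24 [(2R,3R)-2,3-dimethyloxiran-2-yl]methanol
Conditions: Ti(OiPr)4 (10 mol %), D-(−)-diethyl tartrate (12 mol %), t-BuOOH, 4 Å molecular sieves, CH2Cl2, −20 °C
Reagents that add atoms: tert-butyl hydroperoxide CC(C)(C)OO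
Why: Sharpless asymmetric epoxidation: the D-tartrate catalyst sets both epoxide centres, and the E-alkene gives the cis-dimethyl epoxide.

**Step 15**
Reactants: 24 epoxy alcohol
Product: 25 (2S,3R)-2,3-dimethyloxirane-2-carboxylic acid
Conditions: TEMPO (10 mol %), PhI(OAc)2 (2.2 equiv), MeCN/H2O, rt
Reagents that add atoms: water O
Why: Oxoammonium-catalysed oxidation of the primary alcohol through the aldehyde hydrate leaves the epoxide and its stereocenters untouched (only the C2 descriptor changes).

**Step 16**
Reactants: 22 7-hydroxy 9-O-angelate; 25 epoxy acid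
Product: 27 target CNP0149458.1, via mixed anhydride 26 (not isolated)
Conditions: 25, 2,4,6-trichlorobenzoyl chloride, Et3N, THF, rt; then 22, DMAP, toluene, 40 °C
Reagents that add atoms: 2,4,6-trichlorobenzoyl chloride O=C(Cl)c1c(Cl)cc(Cl)cc1Cl (atoms only in 26)
Why: Yamaguchi esterification couples the α-quaternary acid, which cannot epimerise, to the hindered C7 alcohol, so the sensitive epoxide enters last.

**Compound list**
1 | but-2-yn-1-ol | CC#CCO | starting material
2 | triethyl orthoacetate | CC(OCC)(OCC)OCC | starting material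
3 | ethyl 3-methylpenta-3,4-dienoate | C=C=C(C)CC(=O)OCC | intermediate
4 | propane-1,3-diol | OCCCO | starting material
5 | diethyl (3S,4R,6R,7S)-3,7-diethenyl-4,6-dihydroxy-3,7-dimethylnonanedioate | CCOC(=O)C[C@@](C)(C=C)[C@H](O)C[C@@H](O)[C@](C)(C=C)CC(=O)OCC | intermediate
6 | (4S,5R,4'S,5'R)-5,5'-methylenebis(4-ethenyl-4-methyloxolan-2-one) | O=C1C[C@@](C)(C=C)[C@H](O1)C[C@H]2OC(=O)C[C@@]2(C)C=C | intermediate
7 | C2-symmetric tricyclic bis-lactone, 6S,7R,9R,10S, cis-alkene C4=C5 | O=C1C[C@@]2(C)C=C[C@]3(C)CC(=O)O[C@@H]3C[C@H]2O1 | intermediate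
8 | lithium carboxylate, lactone at C6/C7 opened, 7R-OH | O=C1C[C@@]2(C)C=C[C@](C)(CC(=O)[O-])[C@H](O)C[C@H]2O1.[Li+] | intermediate
9 | 7-O-TBS ether TBS ester | O=C1C[C@@]2(C)C=C[C@](C)(CC(=O)O[Si](C)(C)C(C)(C)C)[C@H](O[Si](C)(C)C(C)(C)C)C[C@H]2O1 | intermediate
10 | 7-O-TBS carboxylic acid | O=C1C[C@@]2(C)C=C[C@](C)(CC(=O)O)[C@H](O[Si](C)(C)C(C)(C)C)C[C@H]2O1 | intermediate
11 | Barton ester of 10 | O=C1C[C@@]2(C)C=C[C@](C)(CC(=O)ON3C=CC=CC3=S)[C@H](O[Si](C)(C)C(C)(C)C)C[C@H]2O1 | intermediate
12 | 6,6-dimethyl 7-O-TBS cycloheptene lactone | O=C1C[C@@]2(C)C=CC(C)(C)[C@H](O[Si](C)(C)C(C)(C)C)C[C@H]2O1 | intermediate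
13 | 1-propynylmagnesium bromide | CC#C[Mg]Br | starting material
14 | ynone alcohol, 9R-OH, 10S, 7R-OTBS | CC#CC(=O)C[C@@]1(C)C=CC(C)(C)[C@H](O[Si](C)(C)C(C)(C)C)C[C@H]1O | intermediate
15 | angelic acid, (Z)-2-methylbut-2-enoic acid | C/C=C(/C)C(=O)O | starting material
16 | angelic 2,4,6-trichlorobenzoic anhydride | C/C=C(/C)C(=O)OC(=O)c1c(Cl)cc(Cl)cc1Cl | intermediate
17 | 9-O-angelate ynone | CC#CC(=O)C[C@@]1(C)C=CC(C)(C)[C@H](O[Si](C)(C)C(C)(C)C)C[C@H]1OC(=O)/C(C)=C\C | intermediate
18 | 4S,5R-epoxide of 17 | CC#CC(=O)C[C@@]1(C)[C@@H]2O[C@@H]2C(C)(C)[C@H](O[Si](C)(C)C(C)(C)C)C[C@H]1OC(=O)/C(C)=C\C | intermediate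
19 | bicyclic 5S-hydroxy enone, 4R,7R,9R,10S | CC1=CC(=O)C[C@@]2(C)[C@@H]1[C@H](O)C(C)(C)[C@H](O[Si](C)(C)C(C)(C)C)C[C@H]2OC(=O)/C(C)=C\C | intermediate
20 | C5 mesylate of 19 | CC1=CC(=O)C[C@@]2(C)[C@@H]1[C@H](OS(C)(=O)=O)C(C)(C)[C@H](O[Si](C)(C)C(C)(C)C)C[C@H]2OC(=O)/C(C)=C\C | intermediate
21 | 7-O-TBS 9-O-angeloyl longipin-2-en-1-one | C/C=C(/C)C(=O)O[C@@H]1C[C@@H](O[Si](C)(C)C(C)(C)C)C(C)(C)[C@@H]2[C@H]3C(=O)C=C(C)[C@@H]2[C@]31C | intermediate
22 | 7-hydroxy 9-O-angeloyl longipin-2-en-1-one | C/C=C(/C)C(=O)O[C@@H]1C[C@@H](O)C(C)(C)[C@@H]2[C@H]3C(=O)C=C(C)[C@@H]2[C@]31C | intermediate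
23 | (E)-2-methylbut-2-en-1-ol | C/C=C(\C)CO | starting material
24 | [(2R,3R)-2,3-dimethyloxiran-2-yl]methanol | OC[C@@]1(C)O[C@@H]1C | intermediate
25 | (2S,3R)-2,3-dimethyloxirane-2-carboxylic acid | OC(=O)[C@@]1(C)O[C@@H]1C | intermediate
26 | mixed anhydride of 25 and 2,4,6-trichlorobenzoic acid | O=C(OC(=O)[C@@]1(C)O[C@@H]1C)c1c(Cl)cc(Cl)cc1Cl | intermediate
27 | CNP0149458.1 | C/C=C(/C)C(=O)O[C@@H]1C[C@@H](OC(=O)[C@@]2(C)O[C@@H]2C)C(C)(C)[C@@H]2[C@H]3C(=O)C=C(C)[C@@H]2[C@]31C | target

**Step count**
- Total step count: 16.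
- Longest linear sequence: 14 (steps 1–13 and 16).

**Steps most likely to fail**

**Step 12.**
- What may go wrong: substitution at C5, which lies next to the quaternary C6, may be slow. Proton transfer to the extended enolate and loss of methanesulfonic acid toward C4 could then overtake ring closure.
- Fallback, from 19 back to 21: the C5 alcohol is oxidised (Dess–Martin periodinane) to the C5 ketone F7.
- Norrish–Yang photocyclisation of F7 (abstraction of a C11 hydrogen, then biradical closure) gives the C5 cyclobutanol F8.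
- F8 is acylated with methyl oxalyl chloride to the methyl oxalate F9, and radical deoxygenation with Bu3SnH/AIBN at the bridgehead gives 21.

**Step 10.**
- What may go wrong: the two similar C–O bonds of the epoxide may cleave without selectivity, the wrong (C5) radical may be reduced early, or the C4 radical may attack 5-exo.
- Fallback, from 17 back to 19: hydroiodination of the ynone (NaI, AcOH) gives the (Z)-β-iodo enone F5.
- Tin-hydride-mediated vinyl radical cyclisation of F5 under dry air (6-exo-trig onto C4, which fixes the regiochemistry through the tether; oxygen capture at C5 anti to the new bond) gives the C5 hydroperoxide F6.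
- PPh3 reduces F6 to 19.

**Step 2.**
- What may go wrong: base or metal may isomerise the allenoate to the conjugated dienoate, loss of E/Z control in the σ-allyl may erode selectivity at the quaternary carbons, or the reaction may stall at the mono-adduct.
- Fallback, from 3 back to 6: copper-catalysed hydroboration of 3 with pinacolborane gives the (E)-allylboronate F1.
- Chiral phosphoric acid-catalysed allylboration of commercial 3-(tert-butyldimethylsilyloxy)propanal with F1, with lactonisation on work-up, gives the silyloxyethyl lactone F2.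
- TBAF gives the hydroxyethyl lactone F3, and Dess–Martin oxidation gives the aldehyde F4.
- A second allylboration of F4 with F1, again with lactonisation, gives 6.

**Further compounds**
F1 | step 2 | ethyl (E)-3-methyl-5-(4,4,5,5-tetramethyl-1,3,2-dioxaborolan-2-yl)pent-3-enoate | CCOC(=O)C/C(C)=C/CB1OC(C)(C)C(C)(C)O1
F2 | step 2 | (4S,5R)-5-[2-(tert-butyldimethylsilyloxy)ethyl]-4-ethenyl-4-methyloxolan-2-one | O=C1C[C@@](C)(C=C)[C@H](O1)CCO[Si](C)(C)C(C)(C)C
F3 | step 2 | (4S,5R)-4-ethenyl-5-(2-hydroxyethyl)-4-methyloxolan-2-one | O=C1C[C@@](C)(C=C)[C@H](O1)CCO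
F4 | step 2 | 2-[(2R,3S)-3-ethenyl-3-methyl-5-oxooxolan-2-yl]acetaldehyde | O=C1C[C@@](C)(C=C)[C@H](O1)CC=O
F5 | step 10 | (Z)-β-iodo enone from 17 | C/C(I)=C/C(=O)C[C@@]1(C)C=CC(C)(C)[C@H](O[Si](C)(C)C(C)(C)C)C[C@H]1OC(=O)/C(C)=C\C
F6 | step 10 | C5 hydroperoxide corresponding to 19 | CC1=CC(=O)C[C@@]2(C)[C@@H]1[C@H](OO)C(C)(C)[C@H](O[Si](C)(C)C(C)(C)C)C[C@H]2OC(=O)/C(C)=C\C
F7 | step 12 | C5 ketone from 19 | CC1=CC(=O)C[C@@]2(C)[C@@H]1C(=O)C(C)(C)[C@H](O[Si](C)(C)C(C)(C)C)C[C@H]2OC(=O)/C(C)=C\C
F8 | step 12 | 5-hydroxy derivative of 21 | C/C=C(/C)C(=O)O[C@@H]1C[C@@H](O[Si](C)(C)C(C)(C)C)C(C)(C)[C@]2(O)[C@H]3C(=O)C=C(C)[C@@H]2[C@]31C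
F9 | step 12 | methyl oxalate of F8 | C/C=C(/C)C(=O)O[C@@H]1C[C@@H](O[Si](C)(C)C(C)(C)C)C(C)(C)[C@]2(OC(=O)C(=O)OC)[C@H]3C(=O)C=C(C)[C@@H]2[C@]31C
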